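**Retrosynthetic overview**
1. The quaternary C8 is made last, by ligand-controlled dearomative C-prenylation of a fully substituted 5,7-dihydroxychromanone acid.
2. The (S)-hexanoic acid arm comes from an organocatalytic Friedel–Crafts addition of the single free arene position to hex-2-enal, then oxidation.
3. Both rings are made in one flask from an acyclic hydroxy-triketo tert-butyl ester: the pyranone closes first (cyclodehydration), the carbocycle second (acylketene, 6π closure, aromatisation).
4. The triketo ester comes from a β-keto ester by two Claisen-type acylations: acetyl, then the Evans syn-aldol Weinreb amide that carries both pyranone stereocentres.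
5. The β-keto ester and its remote stereocentre come from (R)-limonene oxide: ring cleavage, one-carbon homologation with methylenation, Claisen condensation with tert-butyl acetate.

Assumption: the commercial cis/trans mixture of (R)-(+)-limonene 1,2-oxide is used, since both epoxide isomers give the same keto-aldehyde.
Assumption: the sense of induction of the (R,R) ligand in step 11 is not established for this substrate; if the C8 epimer dominates, the (S,S) ligand is used instead.

**Route**

Step 1
Reactants: 1 (4R)-limonene 1,2-oxide (cis/trans mixture)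
Product: 2 (3R)-6-oxo-3-(prop-1-en-2-yl)heptanal
Conditions: H5IO6 (1.1 equiv), THF/H2O, 0 °C to rt
Reagents that add atoms: water, O
Why: Epoxide hydrolysis and periodate glycol cleavage (Malaprade-type) open the terpene ring between C1 and C2 without touching the isopropenyl group, so the stereocentre is carried unchanged from the chiral pool.

Step 2
Reactants: 2 (3R)-6-oxo-3-(prop-1-en-2-yl)heptanal; 3 (methoxymethyl)triphenylphosphonium chloride; 4 methyltriphenylphosphonium bromide
Product: 6 (4R)-1-methoxy-7-methyl-4-(prop-1-en-2-yl)octa-1,7-diene (E/Z mixture), via keto enol ether 5 (not isolated)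
Conditions: 3 (1.05 equiv), KOt-Bu, THF, 0 °C, then 2, −78 to 0 °C; then ylide from 4 (2.5 equiv) and KOt-Bu, 0 °C to rt
Reagents that add atoms: 3 (methoxymethyl)triphenylphosphonium chloride, COC[P+](c1ccccc1)(c1ccccc1)c1ccccc1.[Cl-]; 4 methyltriphenylphosphonium bromide, C[P+](c1ccccc1)(c1ccccc1)c1ccccc1.[Br-]
Why: In this sequential one-pot Wittig olefination the aldehyde reacts first with one equivalent of the methoxymethylene ylide at low temperature and the methyl ketone is then methylenated by the second ylide, with no stereocentre formed and the enol ether geometry irrelevant.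

Step 3
Reactants: 6 (4R)-1-methoxy-7-methyl-4-(prop-1-en-2-yl)octa-1,7-diene
Product: 7 methyl (4R)-7-methyl-4-(prop-1-en-2-yl)oct-7-enoate
Conditions: pyridinium chlorochromate [C5H5NH][CrO3Cl] (2.5 equiv), CH2Cl2, rt
Reagents that add atoms: pyridinium chlorochromate, [O-][Cr](=O)(=O)Cl.c1cc[nH+]cc1
Why: Chlorochromate oxidation of the electron-rich enol ether to the ester gives the one-carbon-homologated methyl ester while the isolated 1,1-disubstituted alkenes are inert at room temperature and no stereocentre is affected.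

Step 4
Reactants: 7 methyl (4R)-7-methyl-4-(prop-1-en-2-yl)oct-7-enoate; 8 tert-butyl acetate
Product: 9 tert-butyl (6R)-9-methyl-3-oxo-6-(prop-1-en-2-yl)dec-9-enoate
Conditions: 8 (2.5 equiv), LiN(i-Pr)2 (2.5 equiv), THF, −78 °C; then 7, −78 to −30 °C; aq. NH4Cl
Reagents that add atoms: 8 tert-butyl acetate, CC(=O)OC(C)(C)C
Why: Crossed Claisen condensation of the preformed lithium enolate of tert-butyl acetate with the methyl ester gives the β-keto ester, the excess enolate taking up the acidic product proton, and no new stereocentre is formed.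

Step 5
Reactants: 9 tert-butyl (6R)-9-methyl-3-oxo-6-(prop-1-en-2-yl)dec-9-enoate; 10 N-methoxy-N-methylacetamide
Product: 11 tert-butyl 3,5-dioxo-4-[(2R)-5-methyl-2-(prop-1-en-2-yl)hex-5-en-1-yl]hexanoate
Conditions: LiN(i-Pr)2 (2.2 equiv), THF, −78 to 0 °C; then 10 (1.2 equiv), −78 to −20 °C; aq. NH4Cl
Reagents that add atoms: 10 N-methoxy-N-methylacetamide, CC(=O)N(C)OC
Why: Weiler-type dianion formation puts the second charge on the only γ-carbon, which is acylated by the Weinreb amide through a stable chelated tetrahedral adduct that prevents proton quench and over-addition, and the new methine is labile and later becomes an arene carbon.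

Step 6
Reactants: 12 (4S)-4-benzyl-3-propanoyl-1,3-oxazolidin-2-one; 13 acetaldehyde
Product: 14 (4S)-4-benzyl-3-[(2S,3R)-3-hydroxy-2-methylbutanoyl]-1,3-oxazolidin-2-one
Conditions: Bu2BOTf (1.1 equiv), i-Pr2NEt (1.3 equiv), CH2Cl2, 0 °C; 13 (3 equiv), −78 to 0 °C; pH 7 buffer, MeOH, H2O2
Reagents that add atoms: 13 acetaldehyde, CC=O
Why: Evans syn-aldol reaction through the Z-boron enolate and a Zimmerman–Traxler transition state, in which the benzyl group of the (S)-auxiliary blocks one enolate face, sets the (2S,3R) syn pair that becomes C3 and C2 of the pyranone.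

Step 7
Reactants: 14 (4S)-4-benzyl-3-[(2S,3R)-3-hydroxy-2-methylbutanoyl]-1,3-oxazolidin-2-one
Product: 15 (2S,3R)-3-hydroxy-N-methoxy-N,2-dimethylbutanamide
Conditions: MeNHOMe·HCl (3 equiv), Al(CH3)3 (3 equiv), CH2Cl2, −20 °C to rt
Reagents that add atoms: N,O-dimethylhydroxylamine hydrochloride, CNOC.Cl
Why: Aluminium amide transamination to the Weinreb amide, assisted by the free β-hydroxyl, removes the auxiliary without epimerising the α-centre.

Step 8
Reactants: 11 tert-butyl 3,5-dioxo-4-[(2R)-5-methyl-2-(prop-1-en-2-yl)hex-5-en-1-yl]hexanoate; 15 (2S,3R)-3-hydroxy-N-methoxy-N,2-dimethylbutanamide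
Product: 16 tert-butyl (8S,9R)-9-hydroxy-8-methyl-4-[(2R)-5-methyl-2-(prop-1-en-2-yl)hex-5-en-1-yl]-3,5,7-trioxodecanoate (in equilibrium with its six-membered hemiketal)
Conditions: 11, LiN(i-Pr)2 (3.1 equiv), THF, −78 to 0 °C; then lithium alkoxide of 15 (15 + 1.0 equiv LiN(i-Pr)2), −78 to −20 °C; AcOH, −78 °C; aq. NH4Cl
Reagents that add atoms: none
Why: In this polyanion Claisen-type acylation the trianion of the 3,5-diketo ester reacts at its last-formed terminal methyl carbanion with the Weinreb amide, whose lithium alkoxide and chelated tetrahedral adduct protect the hydroxyl and the α-stereocentre until the acidic quench.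

Step 9
Reactants: 16 tert-butyl (8S,9R)-9-hydroxy-8-methyl-4-[(2R)-5-methyl-2-(prop-1-en-2-yl)hex-5-en-1-yl]-3,5,7-trioxodecanoate
Product: 19 (2R,3S)-5,7-dihydroxy-2,3-dimethyl-8-[(2R)-5-methyl-2-(prop-1-en-2-yl)hex-5-en-1-yl]-2,3-dihydro-4H-chromen-4-one, via dihydropyranone 17 (not isolated), via acylketene 18 (not isolated)
Conditions: PPTS (0.2 equiv), 4 Å MS, toluene (0.005 M), 60 °C, 2 h; then 110 °C, 3 h, N2 sweep
Reagents that add atoms: none
Why: Proposed new method: mild acid turns the δ-hydroxy-β-diketone into the cis-2,3-dihydro-4-pyranone with retention at both centres (the only six-membered closure possible, which fixes the ring oxygen next to the alkylated carbon and removes the enol oxygen that would otherwise give a pyrone), then thermal loss of tert-butanol from the β-keto ester gives an acylketene whose dienylketene enol tautomer closes by 6π-electrocyclisation and tautomerises to the arene, the closest known reaction types being hydroxy-diketone cyclodehydration to dihydropyranones, acylketene generation from tert-butyl acetoacetates or dioxinones with biomimetic aromatisation, and the electrocyclic step of the Danheiser benzannulation.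

Step 10
Reactants: 19 (2R,3S)-5,7-dihydroxy-2,3-dimethyl-8-[(2R)-5-methyl-2-(prop-1-en-2-yl)hex-5-en-1-yl]-2,3-dihydro-4H-chromen-4-one; 20 (E)-hex-2-enal
Product: 22 (3S)-3-[(2R,3S)-5,7-dihydroxy-2,3-dimethyl-8-[(2R)-5-methyl-2-(prop-1-en-2-yl)hex-5-en-1-yl]-4-oxo-3,4-dihydro-2H-chromen-6-yl]hexanoic acid, via lactol 21 (not isolated)
Conditions: 20 (1.5 equiv), (R)-2-[diphenyl(trimethylsilyloxy)methyl]pyrrolidine (20 mol%), PhCO2H (20 mol%), CH2Cl2, 0 °C to rt; then t-BuOH/H2O, 2-methyl-2-butene (40 equiv), NaH2PO4, NaClO2, 0 °C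
Reagents that add atoms: 20 (E)-hex-2-enal, CCC/C=C/C=O; sodium chlorite, [Na+].[O-]Cl=O
Why: Iminium-catalysed asymmetric Friedel–Crafts conjugate addition of the only free, doubly ortho-hydroxylated arene carbon to the enal, with the (R)-diarylprolinol silyl ether shielding one face of the E-iminium ion so that the (S) benzylic centre results, is followed in the same flask by Pinnick oxidation of the lactol to the acid.

Step 11
Reactants: 22 (3S)-3-[(2R,3S)-5,7-dihydroxy-2,3-dimethyl-8-[(2R)-5-methyl-2-(prop-1-en-2-yl)hex-5-en-1-yl]-4-oxo-3,4-dihydro-2H-chromen-6-yl]hexanoic acid; 23 3-methylbut-2-en-1-yl acetate (prenyl acetate)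
Product: 24 CNP0294320.1, (3S)-3-[(2R,3S,8R)-5-hydroxy-2,3-dimethyl-8-(3-methylbut-2-en-1-yl)-8-[(2R)-5-methyl-2-(prop-1-en-2-yl)hex-5-en-1-yl]-4,7-dioxo-3,4,7,8-tetrahydro-2H-chromen-6-yl]hexanoic acid
Conditions: 23 (1.3 equiv), Pd2(dba)3·CHCl3 (2.5 mol%), (R,R)-DACH-phenyl Trost ligand (7.5 mol%), Cs2CO3 (2.2 equiv), degassed THF, 0 °C to rt; 1 M HCl work-up
Reagents that add atoms: 23 3-methylbut-2-en-1-yl acetate, CC(C)=CCOC(C)=O
Why: Proposed new method: the cesium 7-phenoxide attacks the ligand-bound π-prenyl palladium cation at its unsubstituted terminus through C8 (less hindered than C6, which carries the secondary alkyl arm), O-prenyl ethers and the prenyl carboxylate re-ionise under zerovalent palladium so the irreversible C8–C bond accumulates, and the chiral ligand pocket differentiates the two faces of the planar phenoxide to set the C8 quaternary centre, the closest known reaction type being Tsuji–Trost asymmetric allylic alkylation used for dearomatisation of naphthols and phenols.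

**Compound list**
1 | (4R)-limonene 1,2-oxide, cis/trans mixture | CC12CC[C@H](CC1O2)C(C)=C | starting material
2 | (3R)-6-oxo-3-(prop-1-en-2-yl)heptanal | CC(=O)CC[C@H](CC=O)C(=C)C | intermediate
3 | (methoxymethyl)triphenylphosphonium chloride | COC[P+](c1ccccc1)(c1ccccc1)c1ccccc1.[Cl-] | starting material
4 | methyltriphenylphosphonium bromide | C[P+](c1ccccc1)(c1ccccc1)c1ccccc1.[Br-] | starting material
5 | (5R)-8-methoxy-5-(prop-1-en-2-yl)oct-7-en-2-one, E/Z mixture | CC(=O)CC[C@H](CC=COC)C(=C)C | intermediate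
6 | (4R)-1-methoxy-7-methyl-4-(prop-1-en-2-yl)octa-1,7-diene, E/Z mixture | C=C(C)CC[C@H](CC=COC)C(=C)C | intermediate
7 | methyl (4R)-7-methyl-4-(prop-1-en-2-yl)oct-7-enoate | C=C(C)CC[C@H](CCC(=O)OC)C(=C)C | intermediate
8 | tert-butyl acetate | CC(=O)OC(C)(C)C | starting material
9 | tert-butyl (6R)-9-methyl-3-oxo-6-(prop-1-en-2-yl)dec-9-enoate | C=C(C)CC[C@H](CCC(=O)CC(=O)OC(C)(C)C)C(=C)C | intermediate
10 | N-methoxy-N-methylacetamide | CC(=O)N(C)OC | starting material
11 | tert-butyl 3,5-dioxo-4-[(2R)-5-methyl-2-(prop-1-en-2-yl)hex-5-en-1-yl]hexanoate, C4 epimers and enol forms | C=C(C)CC[C@H](CC(C(C)=O)C(=O)CC(=O)OC(C)(C)C)C(=C)C | intermediate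
12 | (4S)-4-benzyl-3-propanoyl-1,3-oxazolidin-2-one | CCC(=O)N1[C@@H](Cc2ccccc2)COC1=O | starting material
13 | acetaldehyde | CC=O | starting material
14 | (4S)-4-benzyl-3-[(2S,3R)-3-hydroxy-2-methylbutanoyl]-1,3-oxazolidin-2-one | O[C@H](C)[C@H](C)C(=O)N1[C@@H](Cc2ccccc2)COC1=O | intermediate
15 | (2S,3R)-3-hydroxy-N-methoxy-N,2-dimethylbutanamide | O[C@H](C)[C@H](C)C(=O)N(C)OC | intermediate
16 | tert-butyl (8S,9R)-9-hydroxy-8-methyl-4-[(2R)-5-methyl-2-(prop-1-en-2-yl)hex-5-en-1-yl]-3,5,7-trioxodecanoate, open form of the hemiketal | C=C(C)CC[C@H](CC(C(=O)CC(=O)OC(C)(C)C)C(=O)CC(=O)[C@@H](C)[C@@H](C)O)C(=C)C | intermediate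
17 | tert-butyl (6R)-4-[(2R,3S)-2,3-dimethyl-4-oxo-3,4-dihydro-2H-pyran-6-yl]-9-methyl-3-oxo-6-(prop-1-en-2-yl)dec-9-enoate | C=C(C)CC[C@H](CC(C(=O)CC(=O)OC(C)(C)C)C1=CC(=O)[C@@H](C)[C@@H](C)O1)C(=C)C | intermediate
18 | (6R)-4-[(2R,3S)-2,3-dimethyl-4-oxo-3,4-dihydro-2H-pyran-6-yl]-9-methyl-6-(prop-1-en-2-yl)deca-1,9-diene-1,3-dione (acylketene) | C=C(C)CC[C@H](CC(C(=O)C=C=O)C1=CC(=O)[C@@H](C)[C@@H](C)O1)C(=C)C | intermediate
19 | (2R,3S)-5,7-dihydroxy-2,3-dimethyl-8-[(2R)-5-methyl-2-(prop-1-en-2-yl)hex-5-en-1-yl]-2,3-dihydro-4H-chromen-4-one | C=C(C)CC[C@H](Cc1c(O)cc(O)c2c1O[C@H](C)[C@H](C)C2=O)C(=C)C | intermediate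
20 | (E)-hex-2-enal | CCC/C=C/C=O | starting material
21 | lactol of the (3S)-hexanal adduct at C6 of 19, closed on the 7-oxygen (anomers; equilibrates with the 5-O isomer and the open aldehyde) | C=C(C)CC[C@H](Cc1c2OC(O)C[C@H](CCC)c2c(O)c2c1O[C@H](C)[C@H](C)C2=O)C(=C)C | intermediate
22 | (3S)-3-[(2R,3S)-5,7-dihydroxy-2,3-dimethyl-8-[(2R)-5-methyl-2-(prop-1-en-2-yl)hex-5-en-1-yl]-4-oxo-3,4-dihydro-2H-chromen-6-yl]hexanoic acid | C=C(C)CC[C@H](Cc1c(O)c([C@@H](CCC)CC(=O)O)c(O)c2c1O[C@H](C)[C@H](C)C2=O)C(=C)C | intermediate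
23 | 3-methylbut-2-en-1-yl acetate | CC(C)=CCOC(C)=O | starting material
24 | CNP0294320.1, (3S)-3-[(2R,3S,8R)-5-hydroxy-2,3-dimethyl-8-(3-methylbut-2-en-1-yl)-8-[(2R)-5-methyl-2-(prop-1-en-2-yl)hex-5-en-1-yl]-4,7-dioxo-3,4,7,8-tetrahydro-2H-chromen-6-yl]hexanoic acid | C=C(C)CC[C@H](C[C@@]1(CC=C(C)C)C(=O)C([C@@H](CCC)CC(=O)O)=C(O)C2=C1O[C@H](C)[C@H](C)C2=O)C(=C)C | target

**Step count and risks**
Total steps: 11. Longest linear sequence: 9 (steps 1–5, 8–11); steps 6–7 make the aldol fragment.

Most likely to fail, with one fallback each: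

Step 11 (dearomative prenylation). The risks are C8 versus C6 regioselectivity and facial control at a centre remote from every existing stereocentre. The fallback sets out from 22 and returns at 24. Acid 22 is lactonised (EDC·HCl, CH2Cl2) onto the free 7-hydroxyl to give the dihydrocoumarin lactone F1. This masks both the acid and the 7-oxygen, so only the chelated 5-hydroxyl is left and its phenoxide can be C-alkylated only para, at C8. Prenylation of F1 with 23 under achiral Pd(PPh3)4 and Cs2CO3 gives the dearomatised 8-prenyl enol lactone F2 together with its C8 epimer. The two are diastereomers and are separated by chromatography, so C8 is secured by separation rather than by induction. LiOH in THF/H2O at 0 °C then opens the activated enol lactone of F2 to 24.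

Step 9 (two-ring cascade). The risks are sluggish ketene release from the tert-butyl ester at a tolerable temperature, and competing aldol or pyrone closures. The fallback sets out from 7 and returns at 19, using a dioxinone as a lower-temperature ketene source.
- Ester 7 is hydrolysed (LiOH, THF/H2O) to (4R)-7-methyl-4-(prop-1-en-2-yl)oct-7-enoic acid F3.
- F3 is coupled with Meldrum's acid (DCC, DMAP, CH2Cl2) to the acyl Meldrum's acid F4.
- F4 is heated with acetone in toluene at 100 °C to give the dioxinone F5.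
- The γ-anion of F5 (LiN(i-Pr)2, −78 °C) is acetylated with 10 to the keto-dioxinone F6.
- The dianion of F6 is acylated at its terminal methyl with the lithium alkoxide of 15 to give the hydroxy-diketo-dioxinone F7.
- PPTS in toluene at 60 °C, then 100 °C, closes the pyranone and releases acetone to give the same acylketene 18, which closes to 19.

Step 8 (trianion acylation). The risk is slow addition of a tetra-lithiated nucleophile to a hindered, α-branched Weinreb amide. The fallback sets out from 14 and returns at 16. Imide 14 is cleaved (LiOH, H2O2, THF/H2O, 0 °C) to (2S,3R)-3-hydroxy-2-methylbutanoic acid F8. F8 is closed by carboxyl activation (PhSO2Cl, pyridine, 0 °C), with retention at both centres, to the cis-β-lactone (3S,4R)-3,4-dimethyloxetan-2-one F9. The trianion of 11 then opens F9 at its strained, unhindered acyl carbon, with no leaving group to expel, and gives the alkoxide of 16 directly.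

Further compounds
F1 | step 11 | 7-O lactone (3,4-dihydrocoumarin) of acid 22, (S) at the propyl-bearing carbon | C=C(C)CC[C@H](Cc1c2OC(=O)C[C@H](CCC)c2c(O)c2c1O[C@H](C)[C@H](C)C2=O)C(=C)C
F2 | step 11 | (8R)-8-prenyl dearomatised enol lactone of 24 (5-oxo cross-conjugated dienone, lactone on the 7-oxygen) | C=C(C)CC[C@H](C[C@@]1(CC=C(C)C)C2=C([C@@H](CCC)CC(=O)O2)C(=O)C2=C1O[C@H](C)[C@H](C)C2=O)C(=C)C
F3 | step 9 | (4R)-7-methyl-4-(prop-1-en-2-yl)oct-7-enoic acid | C=C(C)CC[C@H](CCC(=O)O)C(=C)C
F4 | step 9 | 2,2-dimethyl-5-[(4R)-7-methyl-4-(prop-1-en-2-yl)oct-7-enoyl]-1,3-dioxane-4,6-dione | C=C(C)CC[C@H](CCC(=O)C1C(=O)OC(C)(C)OC1=O)C(=C)C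
F5 | step 9 | 2,2-dimethyl-6-[(3R)-6-methyl-3-(prop-1-en-2-yl)hept-6-en-1-yl]-4H-1,3-dioxin-4-one | C=C(C)CC[C@H](CCC1=CC(=O)OC(C)(C)O1)C(=C)C
F6 | step 9 | 2,2-dimethyl-6-[(5R)-8-methyl-2-oxo-5-(prop-1-en-2-yl)non-8-en-3-yl]-4H-1,3-dioxin-4-one | C=C(C)CC[C@H](CC(C(C)=O)C1=CC(=O)OC(C)(C)O1)C(=C)C
F7 | step 9 | 6-[(2R,3S,9R)-2-hydroxy-3,12-dimethyl-4,6-dioxo-9-(prop-1-en-2-yl)tridec-12-en-7-yl]-2,2-dimethyl-4H-1,3-dioxin-4-one | C=C(C)CC[C@H](CC(C(=O)CC(=O)[C@@H](C)[C@@H](C)O)C1=CC(=O)OC(C)(C)O1)C(=C)C
F8 | step 8 | (2S,3R)-3-hydroxy-2-methylbutanoic acid | O[C@H](C)[C@H](C)C(=O)O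
F9 | step 8 | (3S,4R)-3,4-dimethyloxetan-2-one | O1[C@H](C)[C@H](C)C1=O
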